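**Retrosynthetic overview**
The target is a 3-methoxyflavone whose ring B has its hydroxyl at C2', next to the C1'–C2 bond. The six atoms O2'–C2'–C1'–C2–C3(OMe)–C4(=O) are therefore treated as the ring of a 3-methoxycoumarin, and C4a of ring A (para to the 7-OMe) is the carbon that must take the acyl carbon.
Last disconnection: C4–C4a, a Fries-type acyl switch, leading back to 4-(2,3-dimethoxyphenoxy)-3,6,7-trimethoxycoumarin, an isomer of the target.
Second disconnection: the O1–C2 aryl vinyl ether bond, leading back to a 4-chlorocoumarin and 2,3-dimethoxyphenol.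
Third disconnection: the coumarin C3–C4 bond, by intramolecular Claisen condensation of an O-methoxyacetyl salicylate.
Ring order: ring B arrives with 1; a lactone ring is annulated to it (step 3); the future ring A is tethered through an ether oxygen (step 5); ring C forms in step 6 as the lactone ring is given up.

Key step: step 6

Remark on the chemistry: 1 (4,5-dimethoxysalicylic acid) is assumed to be purchasable; the target has no stereocentre; cation 9 is written in its ketene–oxocarbenium resonance form.

**Route**

Step 1
Reactants: 1 2-hydroxy-4,5-dimethoxybenzoic acid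
Product: 2 methyl 2-hydroxy-4,5-dimethoxybenzoate
Conditions: MeOH, H2SO4 (cat.), reflux
Reagents that add atoms: methanol, CO
Why: Fischer esterification converts the acid into the methyl ester that later serves as the Claisen electrophile, while the phenol is inert to acidic methanol.

Step 2
Reactants: 2 methyl 2-hydroxy-4,5-dimethoxybenzoate; 3 methoxyacetyl chloride
Product: 4 methyl 4,5-dimethoxy-2-(2-methoxyacetoxy)benzoate
Conditions: Et3N, 4-(dimethylamino)pyridine (cat.), CH2Cl2, 0 °C → rt
Reagents that add atoms: none
Why: O-acylation of a phenol by an acid chloride under nucleophilic catalysis should overcome the hydrogen bond of the salicylate hydroxyl and give the aryl ester cleanly.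

Step 3
Reactants: 4 methyl 4,5-dimethoxy-2-(2-methoxyacetoxy)benzoate
Product: 5 4-hydroxy-3,6,7-trimethoxychromen-2-one
Conditions: LiN(SiMe3)2 (2.2 equiv), THF, −78 → 0 °C; then 1 M HCl
Reagents that add atoms: none
Why: Intramolecular Claisen (Dieckmann-type) condensation, in which the lithium enolate of the methoxyacetate attacks the neighbouring methyl ester in a six-membered closure and deprotonation of the acidic 4-hydroxycoumarin formed pulls the equilibrium forward.

Step 4
Reactants: 5 4-hydroxy-3,6,7-trimethoxychromen-2-one
Product: 6 4-chloro-3,6,7-trimethoxychromen-2-one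
Conditions: POCl3, benzyltriethylammonium chloride (cat.), MeCN, 80 °C; then ice-water
Reagents that add atoms: phosphoryl chloride POCl3, O=P(Cl)(Cl)Cl
Why: Deoxychlorination of a vinylogous carboxylic acid, in which the 4-oxygen is activated as a dichlorophosphate and displaced by chloride through addition–elimination, the standard entry to 4-chlorocoumarins.

Step 5
Reactants: 6 4-chloro-3,6,7-trimethoxychromen-2-one; 7 2,3-dimethoxyphenol
Product: 8 4-(2,3-dimethoxyphenoxy)-3,6,7-trimethoxychromen-2-one
Conditions: K2CO3, DMF, 70 °C
Reagents that add atoms: none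
Why: Addition–elimination (vinylogous acyl substitution) of the phenoxide at C4, which is activated by conjugation with the lactone carbonyl, as is usual for 4-chlorocoumarins with phenols.

Step 6
Reactants: 8 4-(2,3-dimethoxyphenoxy)-3,6,7-trimethoxychromen-2-one
Product: 10 2-(2-hydroxy-4,5-dimethoxyphenyl)-3,7,8-trimethoxychromen-4-one, via ring-opened acylium cation 9 (not isolated)
Conditions: CF3SO3H (anhydrous, excess), (CH2Cl)2, 0 → 60 °C; then ice-water
Reagents that add atoms: none
Why: Proposed new method: in anhydrous CF3SO3H the protonated lactone of 8 should ionise at its acyl–oxygen bond, as an aryl ester does at the outset of a Fries rearrangement, giving cation 9 with the ring B phenol already free; since the carbon that was coumarin C4 carries both the aryloxy oxygen and electron-rich ring B, 9 is a ketene–oxocarbenium ion whose former C3=C4 bond has single-bond character, so the acyl carbon, which starts trans to the aryloxy group, can swing round to it. The one unsubstituted ortho carbon of the 2,3-dimethoxyphenoxy ring, para to a methoxy group, then attacks the acyl carbon in an intramolecular Friedel–Crafts acylation that forms C4–C4a and closes pyranone ring C as a six-membered ring, and proton loss gives the protonated chromone, which should not revert, whereas re-closure of 9 to the lactone only regenerates 8. The nearest known reaction types are the Fries rearrangement of aryl esters in strong acid and the acid-mediated Friedel–Crafts cyclisation of 3-aryloxycinnamic acids to flavones (Ruhemann synthesis). No stereocentre is created, and the C2=C3 alkene is locked inside ring C. The selectivity required is acylation of the aryloxy ring in preference to five-membered closure onto ring B (an indenone): ring B is bonded directly to the cationic carbon and is deactivated, while the aryloxy ring offers a single free, para-activated ortho site reached through a six-membered transition state.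

**Compound list**
1 | 2-hydroxy-4,5-dimethoxybenzoic acid | OC(=O)c1cc(OC)c(OC)cc1O | starting material
2 | methyl 2-hydroxy-4,5-dimethoxybenzoate | COC(=O)c1cc(OC)c(OC)cc1O | intermediate
3 | methoxyacetyl chloride | COCC(=O)Cl | starting material
4 | methyl 4,5-dimethoxy-2-(2-methoxyacetoxy)benzoate | COCC(=O)Oc1cc(OC)c(OC)cc1C(=O)OC | intermediate
5 | 4-hydroxy-3,6,7-trimethoxychromen-2-one | O=c1oc2cc(OC)c(OC)cc2c(O)c1OC | intermediate
6 | 4-chloro-3,6,7-trimethoxychromen-2-one | O=c1oc2cc(OC)c(OC)cc2c(Cl)c1OC | intermediate
7 | 2,3-dimethoxyphenol | COc1cccc(O)c1OC | starting material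
8 | 4-(2,3-dimethoxyphenoxy)-3,6,7-trimethoxychromen-2-one | O=c1oc2cc(OC)c(OC)cc2c(Oc2cccc(OC)c2OC)c1OC | intermediate
9 | ring-opened acylium cation, 1-(2,3-dimethoxyphenoxy)-1-(2-hydroxy-4,5-dimethoxyphenyl)-2-methoxy-3-oxoprop-2-en-1-ylium (ketene–oxocarbenium form) | COC(=C=O)[C+](Oc1cccc(OC)c1OC)c1cc(OC)c(OC)cc1O | intermediate
10 | 2-(2-hydroxy-4,5-dimethoxyphenyl)-3,7,8-trimethoxychromen-4-one | COc1cc(O)c(-c2oc3c(OC)c(OC)ccc3c(=O)c2OC)cc1OC | target

**Step count**
Total steps: 6. Longest linear sequence: 6 steps (1 → 2 → 4 → 5 → 6 → 8 → 10).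

**Steps most likely to fail**

Step 6 (proposed new method). The protonated lactone may simply persist as a stable hydroxybenzopyrylium-type cation without ionising at the acyl–oxygen bond. Alternatively, the aryl vinyl ether C–O bond may cleave first, or acylation may go to ring B. The fallback is a Baker–Venkataraman sequence of known chemistry that sets out from 2 (with 3 and 7) and rejoins the route at 10. Phenol 7 is acylated with 3 (pyridine, CH2Cl2) to give 2,3-dimethoxyphenyl 2-methoxyacetate F1. A Fries rearrangement (BF3·OEt2, 90 °C) then moves the acyl group to the free ortho carbon to give 1-(2-hydroxy-3,4-dimethoxyphenyl)-2-methoxyethan-1-one F2. In parallel, 2 is benzylated (BnBr, K2CO3, DMF) to methyl 2-(benzyloxy)-4,5-dimethoxybenzoate F3 and saponified (LiOH, THF/H2O; then HCl) to 2-(benzyloxy)-4,5-dimethoxybenzoic acid F4. Coupling of F2 with F4 (1-ethyl-3-(3-dimethylaminopropyl)carbodiimide hydrochloride, 4-(dimethylamino)pyridine, CH2Cl2) should give 6-(2-methoxyacetyl)-2,3-dimethoxyphenyl 2-(benzyloxy)-4,5-dimethoxybenzoate F5. Base-induced acyl migration (KOH, pyridine, 50 °C) should give 1-[2-(benzyloxy)-4,5-dimethoxyphenyl]-3-(2-hydroxy-3,4-dimethoxyphenyl)-2-methoxypropane-1,3-dione F6. Cyclodehydration (AcOH, H2SO4 cat., 90 °C) should give 2-[2-(benzyloxy)-4,5-dimethoxyphenyl]-3,7,8-trimethoxychromen-4-one F7. Hydrogenolysis (H2, palladium on carbon (Pd/C), EtOAc) then frees the 2'-hydroxyl to give 10.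

Step 3. The aryl ester enolate may fragment by E1cB loss of the phenoxide (methoxyketene plus the phenoxide of 2) faster than it closes, or the acyl group may be passed between molecules. The fallback removes the aryloxide leaving group from the enolate partner; it sets out from 2 and rejoins at 5. Compound 2 is protected (MOMCl, iPr2NEt, CH2Cl2) as methyl 4,5-dimethoxy-2-(methoxymethoxy)benzoate F8. Crossed Claisen condensation with the lithium enolate of methyl methoxyacetate (LiN(iPr)2, THF, −78 °C, enolate in excess) should give methyl 3-[4,5-dimethoxy-2-(methoxymethoxy)phenyl]-2-methoxy-3-oxopropanoate F9. HCl in MeOH at 60 °C should then remove the acetal, and the freed phenol should lactonise onto the ester to give 5.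

Step 5. Addition at C4 may be slow, because the 3-methoxy group and the two ring methoxy groups feed electron density into the chloro-enone. Attack of the phenoxide at the lactone carbonyl, or hydrolysis back to 5, could then compete. The fallback replaces addition–elimination by metal-catalysed C–O coupling; it sets out from 5 and rejoins at 8. Compound 5 is converted (Tf2O, pyridine, CH2Cl2, 0 °C) into 3,6,7-trimethoxy-2-oxo-2H-chromen-4-yl trifluoromethanesulfonate F10. This is coupled with 7 using Pd(OAc)2, 2-di-tert-butylphosphino-2',4',6'-triisopropylbiphenyl and K3PO4 in toluene at 100 °C. Oxidative addition of zerovalent palladium into the C–O(triflate) bond, followed by C–O reductive elimination, should give 8.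

**Further compounds**
F1 | step 6 | 2,3-dimethoxyphenyl 2-methoxyacetate | COCC(=O)Oc1cccc(OC)c1OC
F2 | step 6 | 1-(2-hydroxy-3,4-dimethoxyphenyl)-2-methoxyethan-1-one | COCC(=O)c1ccc(OC)c(OC)c1O
F3 | step 6 | methyl 2-(benzyloxy)-4,5-dimethoxybenzoate | COC(=O)c1cc(OC)c(OC)cc1OCc1ccccc1
F4 | step 6 | 2-(benzyloxy)-4,5-dimethoxybenzoic acid | OC(=O)c1cc(OC)c(OC)cc1OCc1ccccc1
F5 | step 6 | 6-(2-methoxyacetyl)-2,3-dimethoxyphenyl 2-(benzyloxy)-4,5-dimethoxybenzoate | COCC(=O)c1ccc(OC)c(OC)c1OC(=O)c1cc(OC)c(OC)cc1OCc1ccccc1
F6 | step 6 | 1-[2-(benzyloxy)-4,5-dimethoxyphenyl]-3-(2-hydroxy-3,4-dimethoxyphenyl)-2-methoxypropane-1,3-dione | COC(C(=O)c1ccc(OC)c(OC)c1O)C(=O)c1cc(OC)c(OC)cc1OCc1ccccc1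
F7 | step 6 | 2-[2-(benzyloxy)-4,5-dimethoxyphenyl]-3,7,8-trimethoxychromen-4-one | COc1cc(OCc2ccccc2)c(-c2oc3c(OC)c(OC)ccc3c(=O)c2OC)cc1OC
F8 | step 3 | methyl 4,5-dimethoxy-2-(methoxymethoxy)benzoate | COCOc1cc(OC)c(OC)cc1C(=O)OC
F9 | step 3 | methyl 3-[4,5-dimethoxy-2-(methoxymethoxy)phenyl]-2-methoxy-3-oxopropanoate | COCOc1cc(OC)c(OC)cc1C(=O)C(OC)C(=O)OC
F10 | step 5 | 3,6,7-trimethoxy-2-oxo-2H-chromen-4-yl trifluoromethanesulfonate | O=c1oc2cc(OC)c(OC)cc2c(OS(=O)(=O)C(F)(F)F)c1OC
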